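**Retrosynthetic overview**

- The strategy rests on the pyrrole C3–C4 bond. It joins two carbons that each carry a 5-bromoindol-3-yl ring and each sit beside an imine-level carbon (C2 with CO2Me, C5 with H).
- Cutting C3–C4 and one N–C bond opens the pyrrole to mixed azine 11 of an indolylpyruvate ester and an indolylacetaldehyde. Forward, this is a Piloty–Robinson closure: a [3,3] shift, then loss of one nitrogen.
- Azine 11 comes from NH2-hydrazone 10 and aldehyde 5. Both halves grow from the single N-tosyl aldehyde 2: olefination, hydrolysis and hydrazone formation on one side, Wittig homologation on the other.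
- Ring order: both bromoindoles are bought intact. The pyrrole is the only ring made and is closed last (C3–C4 first, N–C second), followed by one global N-deprotection. No transition metal touches the aryl bromides.

Key step: step 8

Assumption: enol ether 4 is used as its E/Z mixture and the C=N geometries of 10 and 11 are left undefined, because all are lost or equilibrate later. Compound 9 is drawn as the keto tautomer although it should exist largely as the enol. Ts = 4-methylbenzenesulfonyl.

**Route**

Step 1
Reactants: 1 5-bromo-1H-indole-3-carbaldehyde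
Product: 2 5-bromo-1-tosylindole-3-carbaldehyde
Conditions: TsCl, 50% aq NaOH, Bu4NHSO4 (cat.), CH2Cl2, 0 °C to rt
Reagents that add atoms: p-toluenesulfonyl chloride, Cc1ccc(S(=O)(=O)Cl)cc1
Why: Phase-transfer N-sulfonylation of the acidic 3-formylindole N–H is routine, and the electron-poor N-tosyl indole should no longer act as a nucleophile in the later acid, acylation and heating steps.

Step 2
Reactants: 2 5-bromo-1-tosylindole-3-carbaldehyde; 3 (methoxymethyl)triphenylphosphonium chloride
Product: 4 5-bromo-3-(2-methoxyethenyl)-1-tosylindole (E/Z mixture)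
Conditions: 3 (slight excess over base), KOtBu, THF, 0 °C; then 2, 0 °C to rt
Reagents that add atoms: none
Why: Wittig methoxymethylenation of the aromatic aldehyde by the ylide generated in the flask should give the one-carbon-homologated enol ether, and its alkene geometry is irrelevant because both isomers hydrolyse to the same aldehyde.

Step 3
Reactants: 4 5-bromo-3-(2-methoxyethenyl)-1-tosylindole
Product: 5 2-(5-bromo-1-tosylindol-3-yl)acetaldehyde
Conditions: 2 M aq HCl, THF, rt; crude aldehyde used at once
Reagents that add atoms: water, O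
Why: Acid-catalysed enol ether hydrolysis (protonation at the indolyl-bearing carbon, hemiacetal, loss of methanol) should unmask the arylacetaldehyde, and the sulfonyl group keeps the indole from adding to the oxocarbenium ion.

Step 4
Reactants: 2 5-bromo-1-tosylindole-3-carbaldehyde; 6 methyl 2-(tert-butoxycarbonylamino)-2-(dimethoxyphosphoryl)acetate
Product: 7 methyl (Z)-2-(tert-butoxycarbonylamino)-3-(5-bromo-1-tosylindol-3-yl)prop-2-enoate
Conditions: DBU, CH2Cl2, 0 °C to rt
Reagents that add atoms: none
Why: Horner–Wadsworth–Emmons olefination with the phosphonoglycinate anion should give the dehydroamino ester, for which the Z alkene is the usual thermodynamically favoured outcome, and this geometry is lost again in step 5.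

Step 5
Reactants: 7 methyl (Z)-2-(tert-butoxycarbonylamino)-3-(5-bromo-1-tosylindol-3-yl)prop-2-enoate
Product: 9 methyl 3-(5-bromo-1-tosylindol-3-yl)-2-oxopropanoate, via free enamino ester 8 (not isolated)
Conditions: TFA, CH2Cl2, 0 °C to rt; then H2O/THF, rt
Reagents that add atoms: water, O
Why: Acidolysis of the Boc carbamate frees the primary enamine, which tautomerises to the protonated ketimine and should be hydrolysed by water to the alpha-keto ester (enamine/imine hydrolysis), while the sulfonamide, ester and bromide are inert to TFA.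

Step 6
Reactants: 9 methyl 3-(5-bromo-1-tosylindol-3-yl)-2-oxopropanoate
Product: 10 methyl 3-(5-bromo-1-tosylindol-3-yl)-2-hydrazinylidenepropanoate
Conditions: N2H4·H2O (2 equiv, 9 added slowly to it), AcOH (cat.), MeOH/THF, 0 °C, short reaction time
Reagents that add atoms: hydrazine (used as the monohydrate), NN
Why: Hydrazone formation at the ketone carbonyl, the most electrophilic site of an alpha-keto ester, should give the N-unsubstituted hydrazone, and inverse addition into cold excess hydrazine disfavours both the symmetrical azine and attack at the ester.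

Step 7
Reactants: 10 methyl 3-(5-bromo-1-tosylindol-3-yl)-2-hydrazinylidenepropanoate; 5 2-(5-bromo-1-tosylindol-3-yl)acetaldehyde
Product: 11 methyl 3-(5-bromo-1-tosylindol-3-yl)-2-[2-(5-bromo-1-tosylindol-3-yl)ethylidenehydrazinylidene]propanoate (mixed azine)
Conditions: 4 Å molecular sieves, CH2Cl2, rt, no acid
Reagents that add atoms: none
Why: Condensation of the free NH2 of a hydrazone with an aldehyde is the standard entry to unsymmetrical azines, and acid-free dehydrating conditions should keep the two C=N bonds from exchanging.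

Step 8
Reactants: 11 mixed azine
Product: 15 methyl 1-benzoyl-3,4-bis(5-bromo-1-tosylindol-3-yl)pyrrole-2-carboxylate, via dibenzoyl bis-ene-hydrazine 12 (not isolated), via bis(N-benzoylimine) 13 (not isolated), via benzamido-pyrroline 14 (not isolated)
Conditions: PhCOCl (3 equiv), pyridine, 150–170 °C, sealed tube (microwave); aq NaHCO3 work-up
Reagents that add atoms: benzoyl chloride, O=C(Cl)c1ccccc1
Why: Proposed new method: double N-benzoylation of the azine with loss of the two CH2 protons should give the N,N'-dibenzoyl bis-ene-hydrazine 12, whose [3,3]-sigmatropic shift cleaves the weak N–N bond and joins the two indolyl-bearing carbons (the future pyrrole C3–C4 bond) to give the 1,4-bis(N-benzoylimine) 13. Tautomerisation of the ketimine half to its enamide and 5-exo-trig addition of that nitrogen to the aldimine carbon should close the five-membered ring as aminal 14, and loss of benzamide then aromatises it to the N-benzoyl pyrrole. The closest known reaction type is the Piloty–Robinson pyrrole synthesis from symmetrical aldehyde or ketone azines, run with acid and heat or with an aroyl chloride in hot pyridine; it has not been shown for an unsymmetrical azine with an ester on one azine carbon. The two sp3 centres created in the sigmatropic step are transient and are erased on aromatisation, so no stereocontrol is needed. The selectivity required is cross-union of the two different halves at their indolyl-bearing carbons: the N–N link of the preformed mixed azine enforces it, each half has only one alpha-CH2 so the ene-hydrazine regiochemistry is fixed, and the water-free acylating medium should suppress exchange to the symmetrical azines. Both ene-hydrazine halves are conjugated (a 3-vinylindole and an indolyl dehydroamino ester), which should ease their formation, and the N-tosyl groups keep the indoles from attacking the acylimines.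

Step 9
Reactants: 15 methyl 1-benzoyl-3,4-bis(5-bromo-1-tosylindol-3-yl)pyrrole-2-carboxylate
Product: 16 methyl 3,4-bis(5-bromo-1H-indol-3-yl)-1H-pyrrole-2-carboxylate (target)
Conditions: Cs2CO3, MeOH/THF, rt to 50 °C
Reagents that add atoms: none
Why: Methoxide formed from Cs2CO3 in methanol should cleave the N-benzoyl pyrrole by transacylation and both indole N-sulfonyl groups by attack at sulfur (base-mediated methanolysis), while the methyl ester is only degenerately transesterified and the aryl bromides are untouched.

**Compound list**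

1 | 5-bromo-1H-indole-3-carbaldehyde | O=Cc1c[nH]c2ccc(Br)cc12 | starting material
2 | 5-bromo-1-tosylindole-3-carbaldehyde | Cc1ccc(S(=O)(=O)n2cc(C=O)c3cc(Br)ccc32)cc1 | intermediate
3 | (methoxymethyl)triphenylphosphonium chloride | COC[P+](c1ccccc1)(c1ccccc1)c1ccccc1.[Cl-] | starting material
4 | 5-bromo-3-(2-methoxyethenyl)-1-tosylindole (E/Z mixture) | COC=Cc1cn(S(=O)(=O)c2ccc(C)cc2)c2ccc(Br)cc12 | intermediate
5 | 2-(5-bromo-1-tosylindol-3-yl)acetaldehyde | O=CCc1cn(S(=O)(=O)c2ccc(C)cc2)c2ccc(Br)cc12 | intermediate
6 | methyl 2-(tert-butoxycarbonylamino)-2-(dimethoxyphosphoryl)acetate | COC(=O)C(NC(=O)OC(C)(C)C)P(=O)(OC)OC | starting material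
7 | methyl (Z)-2-(tert-butoxycarbonylamino)-3-(5-bromo-1-tosylindol-3-yl)prop-2-enoate | COC(=O)/C(NC(=O)OC(C)(C)C)=C/c1cn(S(=O)(=O)c2ccc(C)cc2)c2ccc(Br)cc12 | intermediate
8 | methyl (Z)-2-amino-3-(5-bromo-1-tosylindol-3-yl)prop-2-enoate (present as its trifluoroacetate salt) | COC(=O)/C(N)=C/c1cn(S(=O)(=O)c2ccc(C)cc2)c2ccc(Br)cc12 | intermediate
9 | methyl 3-(5-bromo-1-tosylindol-3-yl)-2-oxopropanoate | COC(=O)C(=O)Cc1cn(S(=O)(=O)c2ccc(C)cc2)c2ccc(Br)cc12 | intermediate
10 | methyl 3-(5-bromo-1-tosylindol-3-yl)-2-hydrazinylidenepropanoate | COC(=O)C(=NN)Cc1cn(S(=O)(=O)c2ccc(C)cc2)c2ccc(Br)cc12 | intermediate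
11 | methyl 3-(5-bromo-1-tosylindol-3-yl)-2-[2-(5-bromo-1-tosylindol-3-yl)ethylidenehydrazinylidene]propanoate | COC(=O)C(Cc1cn(S(=O)(=O)c2ccc(C)cc2)c2ccc(Br)cc12)=NN=CCc1cn(S(=O)(=O)c2ccc(C)cc2)c2ccc(Br)cc12 | intermediate
12 | methyl 2-{1,2-dibenzoyl-2-[2-(5-bromo-1-tosylindol-3-yl)ethenyl]hydrazinyl}-3-(5-bromo-1-tosylindol-3-yl)prop-2-enoate | COC(=O)C(=Cc1cn(S(=O)(=O)c2ccc(C)cc2)c2ccc(Br)cc12)N(C(=O)c1ccccc1)N(C(=O)c1ccccc1)C=Cc1cn(S(=O)(=O)c2ccc(C)cc2)c2ccc(Br)cc12 | intermediate
13 | methyl 2,5-bis(benzoylimino)-3,4-bis(5-bromo-1-tosylindol-3-yl)pentanoate | COC(=O)C(=NC(=O)c1ccccc1)C(c1cn(S(=O)(=O)c2ccc(C)cc2)c2ccc(Br)cc12)C(C=NC(=O)c1ccccc1)c1cn(S(=O)(=O)c2ccc(C)cc2)c2ccc(Br)cc12 | intermediate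
14 | methyl 5-benzamido-1-benzoyl-3,4-bis(5-bromo-1-tosylindol-3-yl)-4,5-dihydropyrrole-2-carboxylate | COC(=O)C1=C(c2cn(S(=O)(=O)c3ccc(C)cc3)c3ccc(Br)cc23)C(c2cn(S(=O)(=O)c3ccc(C)cc3)c3ccc(Br)cc23)C(NC(=O)c2ccccc2)N1C(=O)c1ccccc1 | intermediate
15 | methyl 1-benzoyl-3,4-bis(5-bromo-1-tosylindol-3-yl)pyrrole-2-carboxylate | COC(=O)c1n(C(=O)c2ccccc2)cc(-c2cn(S(=O)(=O)c3ccc(C)cc3)c3ccc(Br)cc23)c1-c1cn(S(=O)(=O)c2ccc(C)cc2)c2ccc(Br)cc12 | intermediate
16 | methyl 3,4-bis(5-bromo-1H-indol-3-yl)-1H-pyrrole-2-carboxylate | COC(=O)c1[nH]cc(-c2c[nH]c3ccc(Br)cc23)c1-c1c[nH]c2ccc(Br)cc12 | target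

**Step count**

Total steps: 9. Longest linear sequence: 7 steps (1 to 2 to 7 to 9 to 10 to 11 to 15 to 16, that is steps 1, 4, 5, 6, 7, 8 and 9). The aldehyde branch (steps 2 and 3) joins at step 7.

**Steps most likely to fail**

1. Step 8 (proposed new method). The sequence may stall through incomplete acylation of the less nucleophilic, ester-bearing azine nitrogen. Other failure processes are exchange of the mixed azine into the two symmetrical azines before the sigmatropic shift, thermal decomposition at the temperature needed, or chloride-induced loss of the ester methyl group.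
   The fallback uses known chemistry, sets out from keto ester 9 and returns at target 16. The enolate of 9 (LiN(SiMe3)2, THF, −78 °C) would be homocoupled oxidatively with half an equivalent of iodine to the 1,4-diketone dimethyl 3,4-bis(5-bromo-1-tosylindol-3-yl)-2,5-dioxohexanedioate F1. Paal–Knorr condensation with NH4OAc in AcOH would give dimethyl 3,4-bis(5-bromo-1-tosylindol-3-yl)-1H-pyrrole-2,5-dicarboxylate F2. Treatment with Cs2CO3 in MeOH/THF would remove both sulfonyl groups to give dimethyl 3,4-bis(5-bromo-1H-indol-3-yl)-1H-pyrrole-2,5-dicarboxylate F3. Saponification with one equivalent of LiOH in THF/MeOH/H2O, where the first carboxylate deactivates the second ester, would give 3,4-bis(5-bromo-1H-indol-3-yl)-5-(methoxycarbonyl)-1H-pyrrole-2-carboxylic acid F4. Copper-free protodecarboxylation of this pyrrole-2-carboxylic acid (warm TFA, or heating in ethanolamine) would deliver 16.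

2. Step 6. The hydrazone may over-condense with a second molecule of 9 to the symmetrical azine, hydrazine may attack the methyl ester, or it may cleave the N–S bond.
   The fallback sets out from 9 and returns at azine 11, bypassing 10. Compound 9 would be condensed with diethyl phosphorohydrazidate (EtOH, cat. AcOH) to the N-phosphoryl hydrazone methyl 3-(5-bromo-1-tosylindol-3-yl)-2-[(diethoxyphosphoryl)hydrazinylidene]propanoate F5, whose second nitrogen is blocked. Deprotonation with NaH in THF and addition of aldehyde 5 would form the second C=N bond in a Horner-type aza-olefination with loss of diethyl phosphate, giving 11 directly.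

3. Step 7. Reversible C=N exchange may scramble the mixed azine into the two symmetrical azines, and the enolisable aldehyde 5 may self-condense before it is captured.
   The fallback sets out from hydrazone 10 and returns at 11. Oxidation of 10 with MnO2 in CH2Cl2 would give the diazo ester methyl 3-(5-bromo-1-tosylindol-3-yl)-2-diazopropanoate F6. Addition of PPh3 would give the phosphazine methyl 3-(5-bromo-1-tosylindol-3-yl)-2-[(triphenylphosphoranylidene)hydrazinylidene]propanoate F7. Its irreversible, water-free aza-Wittig reaction with aldehyde 5 would furnish 11.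

**Further compounds**

F1 | step 8 | dimethyl 3,4-bis(5-bromo-1-tosylindol-3-yl)-2,5-dioxohexanedioate | COC(=O)C(=O)C(c1cn(S(=O)(=O)c2ccc(C)cc2)c2ccc(Br)cc12)C(c1cn(S(=O)(=O)c2ccc(C)cc2)c2ccc(Br)cc12)C(=O)C(=O)OC
F2 | step 8 | dimethyl 3,4-bis(5-bromo-1-tosylindol-3-yl)-1H-pyrrole-2,5-dicarboxylate | COC(=O)c1[nH]c(C(=O)OC)c(-c2cn(S(=O)(=O)c3ccc(C)cc3)c3ccc(Br)cc23)c1-c1cn(S(=O)(=O)c2ccc(C)cc2)c2ccc(Br)cc12
F3 | step 8 | dimethyl 3,4-bis(5-bromo-1H-indol-3-yl)-1H-pyrrole-2,5-dicarboxylate | COC(=O)c1[nH]c(C(=O)OC)c(-c2c[nH]c3ccc(Br)cc23)c1-c1c[nH]c2ccc(Br)cc12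
F4 | step 8 | 3,4-bis(5-bromo-1H-indol-3-yl)-5-(methoxycarbonyl)-1H-pyrrole-2-carboxylic acid | COC(=O)c1[nH]c(C(=O)O)c(-c2c[nH]c3ccc(Br)cc23)c1-c1c[nH]c2ccc(Br)cc12
F5 | step 6 | methyl 3-(5-bromo-1-tosylindol-3-yl)-2-[(diethoxyphosphoryl)hydrazinylidene]propanoate | COC(=O)C(Cc1cn(S(=O)(=O)c2ccc(C)cc2)c2ccc(Br)cc12)=NNP(=O)(OCC)OCC
F6 | step 7 | methyl 3-(5-bromo-1-tosylindol-3-yl)-2-diazopropanoate | COC(=O)C(=[N+]=[N-])Cc1cn(S(=O)(=O)c2ccc(C)cc2)c2ccc(Br)cc12
F7 | step 7 | methyl 3-(5-bromo-1-tosylindol-3-yl)-2-[(triphenylphosphoranylidene)hydrazinylidene]propanoate | COC(=O)C(Cc1cn(S(=O)(=O)c2ccc(C)cc2)c2ccc(Br)cc12)=NN=P(c1ccccc1)(c1ccccc1)c1ccccc1
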